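(The runs were computed for substances that don't exist; scatter was added.)

- A ratio of 333 stands behind the flask: target formed per catalyst charged, the turnover number, taken from 18% of target at 2.50 min on a catalyst charge of 0.0540% of the starting material.

| flask | starting material | second substrate | capture agent | free catalyst | temperature | remark | time |
|---|---|---|---|---|---|---|---|
| north-east | 1 M | 0.50 M | 0.30 M | 0.54 mM | 25 °C | the very flask that is asked about, followed so far |  |
| south | 1 M | 0.50 M | 0.30 M | 1.1 mM | 20 °C | run made earlier |  |
| flask | 1.0 M | 0.500 M | 0.300 M | 0.54 mM | 25 °C |  | 2.5 min |

| run | time / min | target / % | starting material / % |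
|---|---|---|---|
| north-east | 0.667 | 9 | 89 |
| north-east | 1.33 | 14 | 83 |
| north-east | 2.00 | 16 | 85 |
| north-east | 2.50 | 18 | 83 |
| south | 0.333 | 9 | 90 |
| south | 0.833 | 19 | 78 |
| south | 1.50 | 25 | 75 |
| south | 2.50 | 30 | 69 |

(each reading ± 1.5 percentage points)

- Sunday's: at 2.5 min add starting material, 50.0% of the amount charged, then wait 80 s
- Friday's: at 2.5 min raise the temperature by 15 K, then wait 80 s
- Tuesday's: at 2.5 min add free catalyst, 50.0% of the amount charged, then wait 80 s
- Thursday's: change nothing and wait 80 s more

- the volume of additions can be left aside
- a reading or a percentage of target counts all its forms, free or not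

- target, in percent of the starting material first charged, at 2.5 min
- the remedy with the largest gain of target, or "none" below 2 percentage points (Sunday's / Friday's / Tuesday's / Thursday's / none)
- target present, in percent of the starting material first charged, after Sunday's
- target present, in percent of the starting material first charged, after Tuesday's

- The objection is that this ratio means little if the flask is simply running out of starting material. But 83% of it still reads as present, while the rate of target falls from 0.135 min⁻¹ of the charge over the first reading to 0.0342 min⁻¹ over the last two intervals, which is a quarter of the first rate.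
- A second objection is that an equilibrium or a poison made by the reaction would stall the flask too, and then the level reached would not follow the catalyst. The south run, with twice the catalyst, reads 30% of target, a ratio of 273. This is lower than the flask's, but that run is colder and both ratios carry the scatter. Its target also climbs past 25%, so catalyst goes on working at such levels.
- Is the flask finished, though? Joining the two ends with a rate that decays exponentially gives a decay time of 1.15 min, and so a tail of 1.6 percentage points in the further 80 s. Thursday's earns that tail, and Sunday's and Friday's act on the same remainder of live catalyst.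
- Tuesday's brings new catalyst, and at the same ratio a dose of 50.0% of the charge makes 9 points, which is more than the tail. So this reckoning takes the last reading for "now" and chooses Tuesday's.
- The forecast says 18%, Tuesday's, 19.8% and 25.8%, on the ground that “It points to catalyst death at a fixed turnover number”. Its gain of 7.8 points is smaller than the gain reckoned here.
- The flask gives 17.0% and Tuesday's, with 17.9% after Sunday's and 26.2% after Tuesday's, so the forecast held. The gains are 0.88 points, 1.4 points, 9.3 points and 0.64 points for Sunday's, Friday's, Tuesday's and Thursday's.

    starting material + free catalyst ⇌ catalyst intermediate A (K = 6.50 L mol⁻¹, k = 31.0 L mol⁻¹ s⁻¹, Ea = 51.0 kJ mol⁻¹, ΔH = 16.0 kJ mol⁻¹)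
    catalyst intermediate A → free catalyst + target (k = 13.0 s⁻¹, Ea = 62.0 kJ mol⁻¹)
    second substrate + free catalyst ⇌ catalyst intermediate B (K = 0.980 L mol⁻¹, k = 37.0 L mol⁻¹ s⁻¹, Ea = 37.0 kJ mol⁻¹, ΔH = −64.0 kJ mol⁻¹)
    catalyst intermediate B → free catalyst + second product (k = 420 s⁻¹, Ea = 46.0 kJ mol⁻¹)
    catalyst intermediate B + capture agent → trapped intermediate (k = 6.80 L mol⁻¹ s⁻¹, Ea = 41.0 kJ mol⁻¹)
    second substrate + target ⇌ idle adduct, settled at all times (K = 4.90 L mol⁻¹, ΔH = −11.0 kJ mol⁻¹)
    (constants at 25 °C)

- In the flask at 0.468 min, catalyst intermediate B goes on to free catalyst and second product 210 times as fast as it becomes trapped intermediate, and at 2.50 min the trapped intermediate holds 96.2% of the catalyst while 99.8% of the capture agent remains: this is what the flask has and the ratio of 333 does not show. That ratio still gave 9 points against the 9.3 points of Tuesday's, and for a neighbouring flask with 0.920 mM of free catalyst it gives 30.7%, where that flask stands at 32.1%.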